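**Plan**

- Retrosynthesis: the aryl ether bond C7–O (to umbelliferone), the exocyclic C2=C8 bond (back to a C2 ketone) and the acetate are cut first, leaving cis-2-(silyloxymethyl)-4-hydroxy-3,3-dimethylcyclohexanone.
- Enabling feature: with the carbocycle numbered C1 (CH carrying the C7H2O arm), C2 (carrying methylene C8), C3, C4, C5 (CHOAc) and C6 (CMe2), the latent carbonyl C2 lies 1,4 to the oxygen on C5 through C1 and C6. The atoms C2, C1, C6, C5 and that oxygen can therefore be held as a γ-butyrolactone (oxolan-2-one) ring, and the ring bond C2–C3 is cut to a primary iodide at C3.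
- The lactone is cut at C1–C7 (enolate plus formaldehyde) and at C4–C5 (aldehyde plus allyl), leading back to methyl 3,3-dimethylpent-4-enoate.
- Forward: ozonolysis, allylboration with lactonisation (oxolanone ring), hydroxymethylation, silylation and trimming of allyl to iodoethyl come first. SmI2 then forms C2–C3 and closes the cyclohexanone as the lactone opens; acetylation, methylenation, desilylation and Mitsunobu etherification finish.
- Stereochemistry: C5 comes from the chiral allylborane (reagent control) and C1 from attack of formaldehyde anti to the C5 side chain (substrate control). The ring switch breaks no bond to either centre, so the 3,5-trans lactone becomes the 2,4-cis ketone, which is also the expected more stable epimer.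

Key step: step 7

Remark: the allylborane is specified by its pinene series (lIpc, from (−)-α-pinene) and not by a sign of rotation; this series is taken to add the allyl group to the Re face of an aldehyde, which here gives the (R) carbinol.

**Route**

Step 1
Reactants: 1 methyl 3,3-dimethylpent-4-enoate
Product: 3 methyl 3,3-dimethyl-4-oxobutanoate, via ozonide 2 (not isolated)
Conditions: O3, CH2Cl2, −78 °C; then Me2S, −78 °C to rt
Reagents that add atoms: ozone, [O-][O+]=O
Why: Ozonolysis (Criegee mechanism) of the monosubstituted alkene with reductive cleavage of the secondary ozonide by dimethyl sulfide should give the non-enolisable aldehyde without touching the ester.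

Step 2
Reactants: 3 methyl 3,3-dimethyl-4-oxobutanoate; 4 lIpc2B(allyl), B-(prop-2-en-1-yl)bis(isopinocampheyl)borane of the (−)-α-pinene series, as a salt-free pentane solution
Product: 7 (5R)-4,4-dimethyl-5-(prop-2-en-1-yl)oxolan-2-one, via borinate 5 (not isolated), via hydroxy ester 6 (not isolated)
Conditions: Et2O–pentane, −100 °C to −78 °C; then NaOH, H2O2, H2O, 0 °C to rt; then HCl to pH 2, TsOH (cat.), CH2Cl2, rt
Reagents that add atoms: none
Why: Brown allylboration through a chair Zimmerman–Traxler transition state, in which the lIpc groups on boron direct the allyl group to the Re face of the hindered aldehyde, should set the (R) centre C5 by reagent control, and the γ-hydroxy ester, helped by the gem-dimethyl (Thorpe–Ingold) effect, should lactonise under acid.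

Step 3
Reactants: 7 (5R)-4,4-dimethyl-5-(prop-2-en-1-yl)oxolan-2-one; 8 formaldehyde (monomer, generated by cracking paraformaldehyde)
Product: 10 (3S,5R)-3-(hydroxymethyl)-4,4-dimethyl-5-(prop-2-en-1-yl)oxolan-2-one, via lithium enolate 9 (not isolated)
Conditions: LiN(iPr)2, THF, −78 °C; CH2O gas in N2 stream, −78 to −20 °C; AcOH
Reagents that add atoms: none
Why: Aldol-type hydroxymethylation of the lithium lactone enolate with monomeric formaldehyde should take place on the face anti to the C5 allyl group (and to the pseudoaxial C4 methyl on that same face), giving the 3,5-trans lactone and thereby the C1 stereocentre of the target by substrate control.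

Step 4
Reactants: 10 (3S,5R)-3-(hydroxymethyl)-4,4-dimethyl-5-(prop-2-en-1-yl)oxolan-2-one
Product: 11 (3S,5R)-3-[(tert-butyldimethylsilyloxy)methyl]-4,4-dimethyl-5-(prop-2-en-1-yl)oxolan-2-one
Conditions: TBSCl, imidazole, DMF, 0 °C to rt
Reagents that add atoms: tert-butyldimethylsilyl chloride, CC(C)(C)[Si](C)(C)Cl
Why: Silyl ether formation on the primary alcohol with imidazole as base is mild enough to avoid epimerisation at C3 or β-elimination to the α-methylene lactone.

Step 5
Reactants: 11 (3S,5R)-3-[(tert-butyldimethylsilyloxy)methyl]-4,4-dimethyl-5-(prop-2-en-1-yl)oxolan-2-one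
Product: 13 (3S,5R)-3-[(tert-butyldimethylsilyloxy)methyl]-5-(2-hydroxyethyl)-4,4-dimethyloxolan-2-one, via ozonide 12 (not isolated)
Conditions: O3, CH2Cl2, −78 °C; then NaBH4, MeOH, −78 to 0 °C
Reagents that add atoms: ozone, [O-][O+]=O
Why: Ozonolysis with reductive borohydride work-up shortens the allyl group by one carbon to the 2-hydroxyethyl arm, and the hindered, α-branched lactone should survive NaBH4 at 0 °C.

Step 6
Reactants: 13 (3S,5R)-3-[(tert-butyldimethylsilyloxy)methyl]-5-(2-hydroxyethyl)-4,4-dimethyloxolan-2-one
Product: 14 (3S,5R)-3-[(tert-butyldimethylsilyloxy)methyl]-5-(2-iodoethyl)-4,4-dimethyloxolan-2-one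
Conditions: I2, PPh3, imidazole, CH2Cl2, 0 °C to rt
Reagents that add atoms: iodine, II
Why: Appel-type iodination (Garegg–Samuelsson conditions) replaces the primary hydroxyl by iodide through SN2 attack on the alkoxyphosphonium ion under buffered conditions that spare the silyl ether and the lactone.

Step 7
Reactants: 14 (3S,5R)-3-[(tert-butyldimethylsilyloxy)methyl]-5-(2-iodoethyl)-4,4-dimethyloxolan-2-one
Product: 17 (2S,4R)-2-[(tert-butyldimethylsilyloxy)methyl]-4-hydroxy-3,3-dimethylcyclohexan-1-one, via alkylsamarium 15 (not isolated), via bridged hemiketalate 16 (not isolated)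
Conditions: SmI2 (2.2 equiv, 0.1 M in THF), Fe(dbm)3 (2 mol %, dbm = dibenzoylmethanate), THF, −30 °C to rt; then aq. NH4Cl
Reagents that add atoms: none
Why: Proposed new method: two single-electron transfers from SmI2 (divalent samarium) should convert the primary iodide at C3 into an alkylsamarium (trivalent samarium) that adds to the lactone carbonyl C2 from the face carrying its own tether; the closest known reaction types are the SmI2-promoted intramolecular Barbier-type acyl substitution of iodoalkyl esters and lactones to cyclic ketones and the SmI2 Barbier closure of 3-(iodoalkyl)cycloalkanones to bridgehead bicyclic alcohols, but a lactone whose tether sits on the carbinol carbon, so that the tetrahedral intermediate is bridged, is without precedent. The carbocycle closes 6-exo-trig with the carbonyl oxygen outside the new ring (5-exo-trig if counted through the ring oxygen), giving the 7-oxabicyclo[2.2.1]heptan-1-olate 16. Its strain should drive collapse by cleavage of the C2–O bond, which opens the oxolanone and leaves the cyclohexanone with the C5 oxygen as a samarium alkoxide. No stereocentre is formed and no bond to C1 or C5 is broken, so the 3,5-trans lactone can only emerge as the 2,4-cis ketone, the bridgehead C2 being stereogenic only in transient 16. The step needs carbonyl addition to outrun protonation of the organosamarium, deprotonation at C1 and further reduction of the ketone: the low basicity and high oxophilicity of alkylsamariums, intramolecular delivery, a bare two equivalents of SmI2 and the omission of HMPA (SmI2 in THF alone reduces dialkyl ketones only slowly) should secure this.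

Step 8
Reactants: 17 (2S,4R)-2-[(tert-butyldimethylsilyloxy)methyl]-4-hydroxy-3,3-dimethylcyclohexan-1-one
Product: 18 (1R,3S)-3-[(tert-butyldimethylsilyloxy)methyl]-2,2-dimethyl-4-oxocyclohexyl acetate
Conditions: Ac2O, pyridine, DMAP (cat.), CH2Cl2, 0 °C to rt
Reagents that add atoms: acetic anhydride, CC(=O)OC(C)=O
Why: DMAP-catalysed acylation of the hindered secondary alcohol leaves the C5–O bond untouched, and any base-induced equilibration at the ketone α-carbon would only favour the diequatorial cis arrangement already present.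

Step 9
Reactants: 18 (1R,3S)-3-[(tert-butyldimethylsilyloxy)methyl]-2,2-dimethyl-4-oxocyclohexyl acetate
Product: 19 (1R,3S)-3-[(tert-butyldimethylsilyloxy)methyl]-2,2-dimethyl-4-methylidenecyclohexyl acetate
Conditions: Zn, CH2Br2, TiCl4, THF–CH2Cl2, 0 °C to rt
Reagents that add atoms: dibromomethane, BrCBr
Why: Takai–Lombardo methylenation with the non-basic zinc–titanium gem-dimetallic reagent should convert the hindered, epimerisable β-silyloxy ketone into the exocyclic alkene without epimerisation, β-elimination or attack on the acetate.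

Step 10
Reactants: 19 (1R,3S)-3-[(tert-butyldimethylsilyloxy)methyl]-2,2-dimethyl-4-methylidenecyclohexyl acetate
Product: 20 (1R,3S)-3-(hydroxymethyl)-2,2-dimethyl-4-methylidenecyclohexyl acetate
Conditions: HF·pyridine, pyridine, THF, 0 °C to rt
Reagents that add atoms: none
Why: Buffered fluoride-mediated cleavage of the Si–O bond frees the primary alcohol under conditions too mild for acetate cleavage, acyl migration or isomerisation of the exocyclic alkene.

Step 11
Reactants: 20 (1R,3S)-3-(hydroxymethyl)-2,2-dimethyl-4-methylidenecyclohexyl acetate; 21 umbelliferone (7-hydroxy-2H-chromen-2-one)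
Product: 22 (1R,3S)-2,2-dimethyl-4-methylidene-3-{[(2-oxo-2H-chromen-7-yl)oxy]methyl}cyclohexyl acetate
Conditions: PPh3, DIAD, THF, 0 °C to rt
Reagents that add atoms: none
Why: Mitsunobu etherification couples the acidic phenol with the primary alcohol through its alkoxyphosphonium ion at C7, which is not a stereocentre, under neutral conditions that leave the acetate, the alkene and the coumarin lactone intact.

**Compound list**

1 | methyl 3,3-dimethylpent-4-enoate | COC(=O)CC(C)(C)C=C | starting material
2 | methyl 3-methyl-3-(1,2,4-trioxolan-3-yl)butanoate (ozonide of 1, racemic at the ring carbon) | COC(=O)CC(C)(C)C1OCOO1 | intermediate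
3 | methyl 3,3-dimethyl-4-oxobutanoate | COC(=O)CC(C)(C)C=O | intermediate
4 | lIpc2B(allyl): B-(prop-2-en-1-yl)bis(isopinocampheyl)borane, both isopinocampheyl groups from (−)-α-pinene (oxidation gives (1S,2S,3S,5R)-isopinocampheol) | C=CCB([C@H]1C[C@H]2C[C@@H]([C@@H]1C)C2(C)C)[C@H]1C[C@H]2C[C@@H]([C@@H]1C)C2(C)C | starting material
5 | methyl (4R)-4-[bis(isopinocampheyl)boranyloxy]-3,3-dimethylhept-6-enoate (lIpc groups as in 4) | COC(=O)CC(C)(C)[C@@H](CC=C)OB([C@H]1C[C@H]2C[C@@H]([C@@H]1C)C2(C)C)[C@H]1C[C@H]2C[C@@H]([C@@H]1C)C2(C)C | intermediate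
6 | methyl (4R)-4-hydroxy-3,3-dimethylhept-6-enoate | COC(=O)CC(C)(C)[C@H](O)CC=C | intermediate
7 | (5R)-4,4-dimethyl-5-(prop-2-en-1-yl)oxolan-2-one | C=CC[C@H]1OC(=O)CC1(C)C | intermediate
8 | formaldehyde | C=O | starting material
9 | lithium enolate of 7: lithium (5R)-4,4-dimethyl-5-(prop-2-en-1-yl)-4,5-dihydrofuran-2-olate | C=CC[C@H]1OC(O[Li])=CC1(C)C | intermediate
10 | (3S,5R)-3-(hydroxymethyl)-4,4-dimethyl-5-(prop-2-en-1-yl)oxolan-2-one (3,5-trans) | C=CC[C@H]1OC(=O)[C@H](CO)C1(C)C | intermediate
11 | (3S,5R)-3-[(tert-butyldimethylsilyloxy)methyl]-4,4-dimethyl-5-(prop-2-en-1-yl)oxolan-2-one | C=CC[C@H]1OC(=O)[C@H](CO[Si](C)(C)C(C)(C)C)C1(C)C | intermediate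
12 | ozonide of 11: (3S,5R)-3-[(tert-butyldimethylsilyloxy)methyl]-4,4-dimethyl-5-[(1,2,4-trioxolan-3-yl)methyl]oxolan-2-one (both epimers at the trioxolane carbon) | O1OC(C[C@H]2OC(=O)[C@H](CO[Si](C)(C)C(C)(C)C)C2(C)C)OC1 | intermediate
13 | (3S,5R)-3-[(tert-butyldimethylsilyloxy)methyl]-5-(2-hydroxyethyl)-4,4-dimethyloxolan-2-one | OCC[C@H]1OC(=O)[C@H](CO[Si](C)(C)C(C)(C)C)C1(C)C | intermediate
14 | (3S,5R)-3-[(tert-butyldimethylsilyloxy)methyl]-5-(2-iodoethyl)-4,4-dimethyloxolan-2-one (3,5-trans) | ICC[C@H]1OC(=O)[C@H](CO[Si](C)(C)C(C)(C)C)C1(C)C | intermediate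
15 | (3S,5R)-3-[(tert-butyldimethylsilyloxy)methyl]-5-[2-(diiodosamario)ethyl]-4,4-dimethyloxolan-2-one | I[Sm](I)CC[C@H]1OC(=O)[C@H](CO[Si](C)(C)C(C)(C)C)C1(C)C | intermediate
16 | diiodosamarium 2-exo-[(tert-butyldimethylsilyloxy)methyl]-3,3-dimethyl-7-oxabicyclo[2.2.1]heptan-1-olate | I[Sm](I)O[C@@]12CC[C@@H](O1)C(C)(C)[C@H]2CO[Si](C)(C)C(C)(C)C | intermediate
17 | (2S,4R)-2-[(tert-butyldimethylsilyloxy)methyl]-4-hydroxy-3,3-dimethylcyclohexan-1-one (2,4-cis) | O=C1CC[C@@H](O)C(C)(C)[C@H]1CO[Si](C)(C)C(C)(C)C | intermediate
18 | (1R,3S)-3-[(tert-butyldimethylsilyloxy)methyl]-2,2-dimethyl-4-oxocyclohexyl acetate | O=C1CC[C@@H](OC(C)=O)C(C)(C)[C@H]1CO[Si](C)(C)C(C)(C)C | intermediate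
19 | (1R,3S)-3-[(tert-butyldimethylsilyloxy)methyl]-2,2-dimethyl-4-methylidenecyclohexyl acetate | C=C1CC[C@@H](OC(C)=O)C(C)(C)[C@H]1CO[Si](C)(C)C(C)(C)C | intermediate
20 | (1R,3S)-3-(hydroxymethyl)-2,2-dimethyl-4-methylidenecyclohexyl acetate | C=C1CC[C@@H](OC(C)=O)C(C)(C)[C@H]1CO | intermediate
21 | umbelliferone (7-hydroxy-2H-chromen-2-one) | Oc1ccc2ccc(=O)oc2c1 | starting material
22 | (1R,3S)-2,2-dimethyl-4-methylidene-3-{[(2-oxo-2H-chromen-7-yl)oxy]methyl}cyclohexyl acetate | C=C1CC[C@@H](OC(C)=O)C(C)(C)[C@H]1COc1ccc2ccc(=O)oc2c1 | target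

**Step count and risks**

Total step count: 11. Longest linear sequence: 11 steps (1 to 22).

Steps most likely to fail:

1. Step 7 (proposed new method). The alkylsamarium, or the radical before it, may be quenched by hydrogen abstraction or protonation, or may deprotonate C1, faster than it can reach the carbonyl through the strained bridged transition state; the iodine would then simply be lost. The fallback removes the bridge by opening the lactone before the ring is closed and sets out from 14. Treatment with Me(MeO)NH·HCl and AlMe3 (CH2Cl2, 0 °C) should give (2S,4R)-2-[(tert-butyldimethylsilyloxy)methyl]-4-hydroxy-6-iodo-N-methoxy-N,3,3-trimethylhexanamide F1. This is silylated at once (TMSOTf, 2,6-lutidine, CH2Cl2, −78 °C), before it can relactonise, to (2S,4R)-2-[(tert-butyldimethylsilyloxy)methyl]-6-iodo-N-methoxy-N,3,3-trimethyl-4-(trimethylsilyloxy)hexanamide F2. Iodine–lithium exchange with tert-butyllithium (2.2 equiv, Et2O–pentane, −78 °C) and intramolecular acylation of the alkyllithium by the N-methoxy-N-methylamide (Weinreb amide), a known ring closure of ω-iodo amides to cyclic ketones, would give (2S,4R)-2-[(tert-butyldimethylsilyloxy)methyl]-3,3-dimethyl-4-(trimethylsilyloxy)cyclohexan-1-one F3. Citric acid in MeOH then removes the trimethylsilyl group selectively, and the route is rejoined at 17.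

2. Step 3. The small, very reactive electrophile may show poor facial selectivity, and the aldolate may react further (second hydroxymethylation, retro-aldol, or elimination to the α-methylene lactone). The fallback replaces the aldol by an irreversible SN2 alkylation with a larger electrophile and sets out from 7. The enolate (LiN(iPr)2, THF, −78 °C) is alkylated with benzyl chloromethyl ether to give (3S,5R)-3-[(benzyloxy)methyl]-4,4-dimethyl-5-(prop-2-en-1-yl)oxolan-2-one F4. The benzyl ether is then cleaved with BCl3 (CH2Cl2, −78 °C), which spares the alkene and the lactone, and the route is rejoined at 10.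

3. Step 11. Displacement at C7 of the alkoxyphosphonium ion may be too slow, because C7 is flanked by the quaternary C6 and the methylene-bearing C2, so that the hydrazide by-product is alkylated or the alcohol is recovered. The fallback separates activation from displacement and sets out from 20. Tf2O and 2,6-lutidine (CH2Cl2, −78 °C) should give [(1S,3R)-3-acetoxy-2,2-dimethyl-6-methylidenecyclohexyl]methyl trifluoromethanesulfonate F5. This is displaced by the cesium phenoxide of 21 (Cs2CO3, MeCN, 0 °C to rt), and the route is rejoined at 22.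

Further compounds
F1 | step 7 | (2S,4R)-2-[(tert-butyldimethylsilyloxy)methyl]-4-hydroxy-6-iodo-N-methoxy-N,3,3-trimethylhexanamide | ICC[C@@H](O)C(C)(C)[C@@H](CO[Si](C)(C)C(C)(C)C)C(=O)N(C)OC
F2 | step 7 | (2S,4R)-2-[(tert-butyldimethylsilyloxy)methyl]-6-iodo-N-methoxy-N,3,3-trimethyl-4-(trimethylsilyloxy)hexanamide | ICC[C@@H](O[Si](C)(C)C)C(C)(C)[C@@H](CO[Si](C)(C)C(C)(C)C)C(=O)N(C)OC
F3 | step 7 | (2S,4R)-2-[(tert-butyldimethylsilyloxy)methyl]-3,3-dimethyl-4-(trimethylsilyloxy)cyclohexan-1-one | O=C1CC[C@@H](O[Si](C)(C)C)C(C)(C)[C@H]1CO[Si](C)(C)C(C)(C)C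
F4 | step 3 | (3S,5R)-3-[(benzyloxy)methyl]-4,4-dimethyl-5-(prop-2-en-1-yl)oxolan-2-one | C=CC[C@H]1OC(=O)[C@H](COCc2ccccc2)C1(C)C
F5 | step 11 | [(1S,3R)-3-acetoxy-2,2-dimethyl-6-methylidenecyclohexyl]methyl trifluoromethanesulfonate | C=C1CC[C@@H](OC(C)=O)C(C)(C)[C@H]1COS(=O)(=O)C(F)(F)F
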